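**Retrosynthetic overview**
1. Last C–C bond: the sp3–sp2 bond of the =CH–CH2 linker, made by Negishi coupling of a right-half primary alkylzinc with a left-half (E)-bromomethylene cis-decalin; one final desilylation.
2. Right half: the cyclohexane ring that carries the linker holds four contiguous stereocentres (ring-fusion CH, angular C–CH3, CH–CH2 linker, CH–CH3). This ring and the carbinol ring are closed together from an open-chain (2E,8E,10E)-trienal by an intramolecular Diels–Alder reaction that forms the angular C–fusion CH bond and the linker CH–CH(CH3) bond.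
3. The trienal comes from geranyl acetate (enal end and tether), an isobutyrate silyl ketene acetal (gem-dimethyl carbon; asymmetric aldol sets the carbinol) and (E)-propenylboronic acid (diene end, by iodoolefination and Suzuki coupling).
4. Left half: 2-methylcyclohexanone, auxiliary-controlled Robinson annulation, γ-hydroxylation, hydroxyl-directed hydrogenation (cis fusion), bromomethylenation, C-methylation, axial methyl addition.
5. Ring order: the second ring of the left decalin closes in step 16; both rings of the right decalin close at once in step 11.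

Key step: step 11

Remark on locants: right-half bicyclic compounds use the naphthalene locants of the octalin aldehyde formed in step 11; left-half bicyclic compounds use those of the octalone formed in step 16.
Assumption: the borane promoter made from N-tosyl-D-valine is taken to give the (3S) aldol, by analogy with related isobutyrate aldols; the L-valine promoter would give the antipode.

**Route**

Step 1
Reactants: 1 geranyl acetate
Product: 3 (2E)-3-methyl-6-oxohex-2-en-1-yl acetate, via 6,7-epoxygeranyl acetate 2 (not isolated)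
Conditions: mCPBA (1.05 equiv), CH2Cl2, 0 °C; then H5IO6 (1.2 equiv), THF/H2O, 0 °C to rt
Reagents that add atoms: mCPBA (OOC(=O)c1cccc(Cl)c1)
Why: Peracid epoxidation is selective for the electron-rich 6,7-alkene (the 2,3-alkene is deactivated by the allylic acetate), and periodic acid then opens the epoxide and cleaves the glycol to the aldehyde and acetone (epoxidation followed by periodate cleavage).

Step 2
Reactants: 3 (2E)-3-methyl-6-oxohex-2-en-1-yl acetate; 4 1-methoxy-2-methyl-1-(trimethylsilyloxy)prop-1-ene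
Product: 6 methyl (3S,6E)-8-acetoxy-3-hydroxy-2,2,6-trimethyloct-6-enoate, via trimethylsilyl ether 5 (not isolated)
Conditions: N-tosyl-D-valine (1.0 equiv), BH3·THF (1.0 equiv), CH2Cl2, 0 °C to rt; then 3 and 4 (1.2 equiv), −78 °C; pH 7 buffer, then 1 M HCl
Reagents that add atoms: none
Why: Oxazaborolidinone-promoted asymmetric Mukaiyama aldol: the boron-bound aldehyde is attacked on one face by the silyl ketene acetal, which should set the carbinol carbon as S next to the new gem-dimethyl carbon.

Step 3
Reactants: 6 methyl (3S,6E)-8-acetoxy-3-hydroxy-2,2,6-trimethyloct-6-enoate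
Product: 7 methyl (3S,6E)-8-acetoxy-3-(tert-butyldimethylsilyloxy)-2,2,6-trimethyloct-6-enoate
Conditions: TBSOTf, 2,6-lutidine, CH2Cl2, −78 to 0 °C
Reagents that add atoms: tert-butyldimethylsilyl triflate (CC(C)(C)[Si](C)(C)OS(=O)(=O)C(F)(F)F)
Why: Silyl ether formation; the silyl triflate with a hindered base silylates the secondary alcohol flanked by the quaternary carbon without touching the esters.

Step 4
Reactants: 7 methyl (3S,6E)-8-acetoxy-3-(tert-butyldimethylsilyloxy)-2,2,6-trimethyloct-6-enoate
Product: 8 (3S,6E)-3-(tert-butyldimethylsilyloxy)-2,2,6-trimethyloct-6-ene-1,8-diol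
Conditions: iBu2AlH (5 equiv), CH2Cl2, −78 to 0 °C; aq. potassium sodium tartrate
Reagents that add atoms: none
Why: Hydride reduction with iBu2AlH takes the methyl ester to the primary alcohol and cleaves the acetate in the same operation.

Step 5
Reactants: 8 (3S,6E)-3-(tert-butyldimethylsilyloxy)-2,2,6-trimethyloct-6-ene-1,8-diol
Product: 9 (2E,6S)-6-(tert-butyldimethylsilyloxy)-8-hydroxy-3,7,7-trimethyloct-2-en-1-yl pivalate
Conditions: PivCl (1.05 equiv), pyridine, CH2Cl2, −30 to 0 °C
Reagents that add atoms: pivaloyl chloride (CC(C)(C)C(Cl)=O)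
Why: Selective acylation: the bulky acid chloride reacts with the unhindered allylic primary alcohol far faster than with the neopentyl alcohol next to the silyloxy carbon.

Step 6
Reactants: 9 (2E,6S)-6-(tert-butyldimethylsilyloxy)-8-hydroxy-3,7,7-trimethyloct-2-en-1-yl pivalate
Product: 10 (2E,6S)-6-(tert-butyldimethylsilyloxy)-3,7,7-trimethyl-8-oxooct-2-en-1-yl pivalate
Conditions: Dess–Martin periodinane, NaHCO3, CH2Cl2, 0 °C to rt
Reagents that add atoms: none
Why: Dess–Martin oxidation of the neopentyl alcohol gives the non-enolisable aldehyde under neutral conditions.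

Step 7
Reactants: 10 (2E,6S)-6-(tert-butyldimethylsilyloxy)-3,7,7-trimethyl-8-oxooct-2-en-1-yl pivalate
Product: 11 (2E,6S,8E)-6-(tert-butyldimethylsilyloxy)-9-iodo-3,7,7-trimethylnona-2,8-dien-1-yl pivalate
Conditions: CrCl2 (8 equiv), CHI3 (3 equiv), THF/1,4-dioxane, 0 °C to rt
Reagents that add atoms: iodoform (IC(I)I)
Why: Takai iodoolefination: the gem-dichromium species from CHI3 adds to the hindered aldehyde and eliminates to the (E)-vinyl iodide, favoured further by the α-quaternary carbon.

Step 8
Reactants: 11 (2E,6S,8E)-6-(tert-butyldimethylsilyloxy)-9-iodo-3,7,7-trimethylnona-2,8-dien-1-yl pivalate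
Product: 12 (2E,6S,8E)-6-(tert-butyldimethylsilyloxy)-9-iodo-3,7,7-trimethylnona-2,8-dien-1-ol
Conditions: iBu2AlH (2.5 equiv), CH2Cl2, −78 °C
Reagents that add atoms: none
Why: Reductive ester cleavage removes the pivalate before any palladium step, so no allylic ester is left that could ionise to a π-allyl complex.

Step 9
Reactants: 12 (2E,6S,8E)-6-(tert-butyldimethylsilyloxy)-9-iodo-3,7,7-trimethylnona-2,8-dien-1-ol; 13 (E)-prop-1-enylboronic acid
Product: 14 (2E,6S,8E,10E)-6-(tert-butyldimethylsilyloxy)-3,7,7-trimethyldodeca-2,8,10-trien-1-ol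
Conditions: Pd(PPh3)4 (5 mol%), aq. K3PO4 (3 equiv), THF, 45 °C
Reagents that add atoms: none
Why: Suzuki–Miyaura coupling proceeds with retention at both alkenyl partners and so gives the (E,E)-diene of defined geometry.

Step 10
Reactants: 14 (2E,6S,8E,10E)-6-(tert-butyldimethylsilyloxy)-3,7,7-trimethyldodeca-2,8,10-trien-1-ol
Product: 15 (2E,6S,8E,10E)-6-(tert-butyldimethylsilyloxy)-3,7,7-trimethyldodeca-2,8,10-trienal
Conditions: MnO2 (activated, 20 equiv), CH2Cl2, rt
Reagents that add atoms: none
Why: Allylic oxidation with MnO2 is chemoselective for the allylic alcohol and keeps the E geometry of the trisubstituted enal.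

Step 11
Reactants: 15 (2E,6S,8E,10E)-6-(tert-butyldimethylsilyloxy)-3,7,7-trimethyldodeca-2,8,10-trienal
Product: 16 (1S,2S,4aR,6S,8aS)-6-(tert-butyldimethylsilyloxy)-2,5,5,8a-tetramethyl-1,2,4a,5,6,7,8,8a-octahydronaphthalene-1-carbaldehyde
Conditions: Me2AlCl (1.2 equiv), CH2Cl2, −78 to −20 °C
Reagents that add atoms: none
Why: Coordination of Me2AlCl to the formyl oxygen lowers the enal LUMO, and the (2E)-enal adds suprafacially across the (8E,10E)-diene in a concerted, asynchronous [4+2] cycloaddition; the closest known reaction type is the Lewis-acid-promoted type 1 intramolecular Diels–Alder reaction of terminally activated 1,3,9-decatrienes. The cyclohexene ring (C1–C2–C3–C4–C4a–C8a) closes by the cycloaddition itself (C3–C8 of 15 becomes C8a–C4a, C2–C11 becomes C1–C2), and the carbinol ring (C4a–C5–C6–C7–C8–C8a) closes in the same event as a six-membered chair because the four-atom tether C4–C7 of 15 spans the new C8a–C4a bond. C8a and C1 are tied together by the E geometry of the enal (angular CH3 cis to CHO), C4a and C2 by the E,E geometry of the diene (H4a cis to H2), and the two pairs are linked by the endo position of the aluminium-bound formyl group with the tether exo, which gives the trans ring fusion and puts CHO, the C2 methyl and the angular methyl on one face. The absolute sense comes from C6 of 15, whose silyloxy group sits equatorial in the chair-like tether and so selects the diene face. The step needs endo over exo (trans over cis fusion) and π-facial selectivity; the terminal E-formyl activation under Lewis acid, the gem-dimethyl group that favours the folded reactive conformer, and the equatorial preference of the bulky silyl ether should secure them.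

Step 12
Reactants: 16 (1S,2S,4aR,6S,8aS)-6-(tert-butyldimethylsilyloxy)-2,5,5,8a-tetramethyl-1,2,4a,5,6,7,8,8a-octahydronaphthalene-1-carbaldehyde
Product: 17 (1S,2S,4aR,6S,8aS)-6-(tert-butyldimethylsilyloxy)-2,5,5,8a-tetramethyldecahydronaphthalene-1-carbaldehyde
Conditions: H2 (1 atm), 10% Pd/C, EtOAc, rt
Reagents that add atoms: none
Why: Heterogeneous catalytic hydrogenation saturates the cis-disubstituted ring alkene (no new stereocentre) and leaves the aldehyde and silyl ether intact.

Step 13
Reactants: 17 (1S,2S,4aR,6S,8aS)-6-(tert-butyldimethylsilyloxy)-2,5,5,8a-tetramethyldecahydronaphthalene-1-carbaldehyde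
Product: 18 [(1S,2S,4aR,6S,8aS)-6-(tert-butyldimethylsilyloxy)-2,5,5,8a-tetramethyldecahydronaphthalen-1-yl]methanol
Conditions: NaBH4, MeOH, 0 °C
Reagents that add atoms: none
Why: Borohydride reduction of the aldehyde; the equatorial formyl carbon is not epimerised under these conditions.

Step 14
Reactants: 18 [(1S,2S,4aR,6S,8aS)-6-(tert-butyldimethylsilyloxy)-2,5,5,8a-tetramethyldecahydronaphthalen-1-yl]methanol
Product: 19 (1S,2S,4aR,6S,8aS)-6-(tert-butyldimethylsilyloxy)-1-(iodomethyl)-2,5,5,8a-tetramethyldecahydronaphthalene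
Conditions: I2, PPh3, imidazole, CH2Cl2, 0 °C to rt
Reagents that add atoms: iodine (II)
Why: Appel-type iodination: SN2 displacement of the oxyphosphonium by iodide at the primary carbon, as is usual for β-branched primary alcohols of this decalin type.

Step 15
Reactants: 20 2-methylcyclohexanone (racemic); 21 (R)-1-phenylethylamine
Product: 22 (R)-N-(2-methylcyclohexylidene)-1-phenylethanamine
Conditions: TsOH (cat.), toluene, reflux, Dean–Stark
Reagents that add atoms: none
Why: Imine condensation; the imine equilibrates with its more substituted secondary enamine, which erases the C2 stereocentre of the ketone.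

Step 16
Reactants: 22 (R)-N-(2-methylcyclohexylidene)-1-phenylethanamine; 23 methyl vinyl ketone
Product: 26 (S)-4a-methyl-4,4a,5,6,7,8-hexahydronaphthalen-2(3H)-one, via Michael adduct imine 24 (not isolated), via diketone 25 (not isolated)
Conditions: 23 (1.1 equiv), THF, rt, 48 h; 20% aq. AcOH, rt; then NaOMe, MeOH, 60 °C
Reagents that add atoms: none
Why: Deracemising Michael addition of the chiral enamine tautomer (the phenylethyl group shields one face, which should set the quaternary carbon as S), hydrolysis, then aldol condensation, i.e. an asymmetric Robinson annulation that closes the second ring.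

Step 17
Reactants: 26 (S)-4a-methyl-4,4a,5,6,7,8-hexahydronaphthalen-2(3H)-one
Product: 27 (S)-4a-methyl-3,4,4a,5,6,7-hexahydronaphthalen-2-yl acetate
Conditions: isopropenyl acetate, TsOH (cat.), reflux
Reagents that add atoms: isopropenyl acetate (CC(=C)OC(C)=O)
Why: Acid-catalysed enol acetylation under equilibrating conditions gives the linear (heteroannular) dienol acetate, which activates C8.

Step 18
Reactants: 27 (S)-4a-methyl-3,4,4a,5,6,7-hexahydronaphthalen-2-yl acetate
Product: 28 (4aS,8R)-8-hydroxy-4a-methyl-4,4a,5,6,7,8-hexahydronaphthalen-2(3H)-one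
Conditions: mCPBA, NaHCO3, CH2Cl2/H2O, 0 °C to rt
Reagents that add atoms: mCPBA (OOC(=O)c1cccc(Cl)c1)
Why: Vinylogous Rubottom-type oxidation: the peracid attacks the dienol acetate at its γ-terminus C8 along the axial direction, which should place the new hydroxyl cis to the angular methyl, as in the 6β-hydroxylation of steroidal dienol acetates.

Step 19
Reactants: 28 (4aS,8R)-8-hydroxy-4a-methyl-4,4a,5,6,7,8-hexahydronaphthalen-2(3H)-one
Product: 29 (4aS,8R,8aR)-8-hydroxy-4a-methyloctahydronaphthalen-2(1H)-one (cis-fused)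
Conditions: [Ir(cod)(PCy3)(py)]PF6 (5 mol%), H2 (1 atm), CH2Cl2, rt
Reagents that add atoms: none
Why: Hydroxyl-directed homogeneous hydrogenation: iridium bound to the allylic hydroxyl delivers H2 to the same face of the enone alkene, so H8a ends up cis to the hydroxyl and the angular methyl (cis ring fusion).

Step 20
Reactants: 29 (4aS,8R,8aR)-8-hydroxy-4a-methyloctahydronaphthalen-2(1H)-one
Product: 30 (4aS,8R,8aR)-2,2-(ethylenedioxy)-4a-methyldecahydronaphthalen-8-ol
Conditions: ethylene glycol, pyridinium p-toluenesulfonate, benzene, reflux, Dean–Stark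
Reagents that add atoms: ethylene glycol (OCCO)
Why: Acid-catalysed ketalisation (dioxolane formation) of the only carbonyl; the 8-hydroxyl points away from C2 and cannot form an internal ketal.

Step 21
Reactants: 30 (4aS,8R,8aR)-2,2-(ethylenedioxy)-4a-methyldecahydronaphthalen-8-ol
Product: 31 (4aS,8aR)-2,2-(ethylenedioxy)-4a-methyldecahydronaphthalen-8-one (cis-fused)
Conditions: Dess–Martin periodinane, NaHCO3, CH2Cl2, 0 °C to rt
Reagents that add atoms: none
Why: Dess–Martin oxidation under buffered conditions gives the ketone without epimerising the adjacent ring-fusion carbon.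

Step 22
Reactants: 31 (4aS,8aR)-2,2-(ethylenedioxy)-4a-methyldecahydronaphthalen-8-one
Product: 32 (4aS,8aR,E)-8-(bromomethylene)-2,2-(ethylenedioxy)-4a-methyldecahydronaphthalene
Conditions: Ph3PCH2Br Br (2.5 equiv), NaN(SiMe3)2 (2.4 equiv), THF, −60 °C to rt
Reagents that add atoms: (bromomethyl)triphenylphosphonium bromide (BrC[P+](c1ccccc1)(c1ccccc1)c1ccccc1.[Br-])
Why: Wittig bromomethylenation: the bromine should end up on the side of the ring CH2 and away from the branched ring-fusion carbon (E), as with related α-branched bicyclic ketones, and the weakly basic ylide at low temperature should leave C8a untouched.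

Step 23
Reactants: 32 (4aS,8aR,E)-8-(bromomethylene)-2,2-(ethylenedioxy)-4a-methyldecahydronaphthalene
Product: 33 (4aS,8aR,E)-8-(bromomethylene)-4a-methyloctahydronaphthalen-2(1H)-one
Conditions: pyridinium p-toluenesulfonate, acetone/H2O, 55 °C
Reagents that add atoms: water (O)
Why: Acid-catalysed ketal hydrolysis; the vinyl bromide is inert and C8a is no longer next to a carbonyl.

Step 24
Reactants: 33 (4aS,8aR,E)-8-(bromomethylene)-4a-methyloctahydronaphthalen-2(1H)-one
Product: 35 (1R,4aS,8aR,E)-8-(bromomethylene)-1,4a-dimethyloctahydronaphthalen-2(1H)-one, via trimethylsilyl enol ether 34 (not isolated)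
Conditions: Me3SiOTf, Et3N, CH2Cl2, 0 °C to rt; then MeI, BnMe3NF, 4 Å sieves, THF, rt; then NaOMe (cat.), MeOH, rt
Reagents that add atoms: iodomethane (CI)
Why: Thermodynamic silyl enol ether formation toward C1 (the direction favoured in the steroid-like cis-fused chair that allylic strain from the bromomethylene enforces), fluoride-mediated regiospecific C-methylation, then base equilibration, which should leave the new methyl equatorial and therefore cis to H8a and the angular methyl.

Step 25
Reactants: 35 (1R,4aS,8aR,E)-8-(bromomethylene)-1,4a-dimethyloctahydronaphthalen-2(1H)-one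
Product: 36 (1R,2R,4aS,8aR,E)-8-(bromomethylene)-1,2,4a-trimethyldecahydronaphthalen-2-ol
Conditions: MeAl(OAr)2 (Ar = 2,6-di-tert-butyl-4-methylphenyl, 3 equiv, from Me3Al and ArOH), toluene, −78 °C; MeLi (2 equiv), −78 °C
Reagents that add atoms: methyllithium ([Li]C)
Why: Carbonyl alkylation mediated by a bulky aluminium aryloxide: the Lewis acid binds the carbonyl on its equatorial side and MeLi attacks axially, which should give the equatorial alcohol with the new methyl cis to the other two methyl groups.

Step 26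
Reactants: 19 (1S,2S,4aR,6S,8aS)-6-(tert-butyldimethylsilyloxy)-1-(iodomethyl)-2,5,5,8a-tetramethyldecahydronaphthalene; 36 (1R,2R,4aS,8aR,E)-8-(bromomethylene)-1,2,4a-trimethyldecahydronaphthalen-2-ol
Product: 38 tert-butyldimethylsilyl ether of the target (secondary hydroxyl silylated), via alkylzinc iodide 37 (not isolated)
Conditions: 19 (1.5 equiv), Zn dust (activated with BrCH2CH2Br and Me3SiCl), LiCl, THF, 45 °C; then 36, Pd(OAc)2 (5 mol%), SPhos (10 mol%), THF, rt to 45 °C
Reagents that add atoms: none
Why: LiCl-assisted zinc insertion followed by Negishi coupling: oxidative addition, transmetalation and reductive elimination retain the E geometry of the alkenyl bromide, and the alkylzinc halide tolerates the tertiary hydroxyl and the silyl ether.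

Step 27
Reactants: 38 tert-butyldimethylsilyl ether of the target
Product: 39 CNP0338143.1 (target)
Conditions: Bu4NF (5 equiv), THF, 60 °C
Reagents that add atoms: none
Why: Fluoride-mediated desilylation of the hindered secondary silyl ether; the tertiary alcohol and the trisubstituted alkene are unaffected.

**Compound list**
1 | geranyl acetate | CC(C)=CCC/C(C)=C/COC(C)=O | starting material
2 | (2E)-5-(3,3-dimethyloxiran-2-yl)-3-methylpent-2-en-1-yl acetate (racemic epoxide) | CC(=O)OC/C=C(\C)CCC1OC1(C)C | intermediate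
3 | (2E)-3-methyl-6-oxohex-2-en-1-yl acetate | CC(=O)OC/C=C(\C)CCC=O | intermediate
4 | 1-methoxy-2-methyl-1-(trimethylsilyloxy)prop-1-ene | COC(O[Si](C)(C)C)=C(C)C | starting material
5 | methyl (3S,6E)-8-acetoxy-2,2,6-trimethyl-3-(trimethylsilyloxy)oct-6-enoate | COC(=O)C(C)(C)[C@@H](O[Si](C)(C)C)CC/C(C)=C/COC(C)=O | intermediate
6 | methyl (3S,6E)-8-acetoxy-3-hydroxy-2,2,6-trimethyloct-6-enoate | COC(=O)C(C)(C)[C@@H](O)CC/C(C)=C/COC(C)=O | intermediate
7 | methyl (3S,6E)-8-acetoxy-3-(tert-butyldimethylsilyloxy)-2,2,6-trimethyloct-6-enoate | COC(=O)C(C)(C)[C@@H](O[Si](C)(C)C(C)(C)C)CC/C(C)=C/COC(C)=O | intermediate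
8 | (3S,6E)-3-(tert-butyldimethylsilyloxy)-2,2,6-trimethyloct-6-ene-1,8-diol | OCC(C)(C)[C@@H](O[Si](C)(C)C(C)(C)C)CC/C(C)=C/CO | intermediate
9 | (2E,6S)-6-(tert-butyldimethylsilyloxy)-8-hydroxy-3,7,7-trimethyloct-2-en-1-yl pivalate | OCC(C)(C)[C@@H](O[Si](C)(C)C(C)(C)C)CC/C(C)=C/COC(=O)C(C)(C)C | intermediate
10 | (2E,6S)-6-(tert-butyldimethylsilyloxy)-3,7,7-trimethyl-8-oxooct-2-en-1-yl pivalate | O=CC(C)(C)[C@@H](O[Si](C)(C)C(C)(C)C)CC/C(C)=C/COC(=O)C(C)(C)C | intermediate
11 | (2E,6S,8E)-6-(tert-butyldimethylsilyloxy)-9-iodo-3,7,7-trimethylnona-2,8-dien-1-yl pivalate | I/C=C/C(C)(C)[C@@H](O[Si](C)(C)C(C)(C)C)CC/C(C)=C/COC(=O)C(C)(C)C | intermediate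
12 | (2E,6S,8E)-6-(tert-butyldimethylsilyloxy)-9-iodo-3,7,7-trimethylnona-2,8-dien-1-ol | I/C=C/C(C)(C)[C@@H](O[Si](C)(C)C(C)(C)C)CC/C(C)=C/CO | intermediate
13 | (E)-prop-1-enylboronic acid | C/C=C/B(O)O | starting material
14 | (2E,6S,8E,10E)-6-(tert-butyldimethylsilyloxy)-3,7,7-trimethyldodeca-2,8,10-trien-1-ol | C/C=C/C=C/C(C)(C)[C@@H](O[Si](C)(C)C(C)(C)C)CC/C(C)=C/CO | intermediate
15 | (2E,6S,8E,10E)-6-(tert-butyldimethylsilyloxy)-3,7,7-trimethyldodeca-2,8,10-trienal | C/C=C/C=C/C(C)(C)[C@@H](O[Si](C)(C)C(C)(C)C)CC/C(C)=C/C=O | intermediate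
16 | (1S,2S,4aR,6S,8aS)-6-(tert-butyldimethylsilyloxy)-2,5,5,8a-tetramethyl-1,2,4a,5,6,7,8,8a-octahydronaphthalene-1-carbaldehyde (trans-fused) | O=C[C@H]1[C@@H](C)C=C[C@H]2C(C)(C)[C@@H](O[Si](C)(C)C(C)(C)C)CC[C@]12C | intermediate
17 | (1S,2S,4aR,6S,8aS)-6-(tert-butyldimethylsilyloxy)-2,5,5,8a-tetramethyldecahydronaphthalene-1-carbaldehyde | O=C[C@H]1[C@@H](C)CC[C@H]2C(C)(C)[C@@H](O[Si](C)(C)C(C)(C)C)CC[C@]12C | intermediate
18 | [(1S,2S,4aR,6S,8aS)-6-(tert-butyldimethylsilyloxy)-2,5,5,8a-tetramethyldecahydronaphthalen-1-yl]methanol | OC[C@H]1[C@@H](C)CC[C@H]2C(C)(C)[C@@H](O[Si](C)(C)C(C)(C)C)CC[C@]12C | intermediate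
19 | (1S,2S,4aR,6S,8aS)-6-(tert-butyldimethylsilyloxy)-1-(iodomethyl)-2,5,5,8a-tetramethyldecahydronaphthalene | IC[C@H]1[C@@H](C)CC[C@H]2C(C)(C)[C@@H](O[Si](C)(C)C(C)(C)C)CC[C@]12C | intermediate
20 | 2-methylcyclohexanone (racemic) | CC1CCCCC1=O | starting material
21 | (R)-1-phenylethylamine | C[C@@H](N)c1ccccc1 | starting material
22 | (R)-N-(2-methylcyclohexylidene)-1-phenylethanamine | CC1CCCCC1=N[C@H](C)c1ccccc1 | intermediate
23 | methyl vinyl ketone | C=CC(C)=O | starting material
24 | (R)-N-[(S)-2-methyl-2-(3-oxobutyl)cyclohexylidene]-1-phenylethanamine | CC(=O)CC[C@]1(C)CCCCC1=N[C@H](C)c1ccccc1 | intermediate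
25 | (S)-2-methyl-2-(3-oxobutyl)cyclohexan-1-one | CC(=O)CC[C@]1(C)CCCCC1=O | intermediate
26 | (S)-4a-methyl-4,4a,5,6,7,8-hexahydronaphthalen-2(3H)-one | C[C@@]12CCCCC1=CC(=O)CC2 | intermediate
27 | (S)-4a-methyl-3,4,4a,5,6,7-hexahydronaphthalen-2-yl acetate | C[C@@]12CCCC=C1C=C(OC(C)=O)CC2 | intermediate
28 | (4aS,8R)-8-hydroxy-4a-methyl-4,4a,5,6,7,8-hexahydronaphthalen-2(3H)-one (OH cis to 4a-CH3) | C[C@@]12CCC[C@@H](O)C1=CC(=O)CC2 | intermediate
29 | (4aS,8R,8aR)-8-hydroxy-4a-methyloctahydronaphthalen-2(1H)-one (cis-fused) | C[C@@]12CCC[C@@H](O)[C@@H]1CC(=O)CC2 | intermediate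
30 | (4aS,8R,8aR)-2,2-(ethylenedioxy)-4a-methyldecahydronaphthalen-8-ol | C[C@@]12CCC[C@@H](O)[C@@H]1CC1(OCCO1)CC2 | intermediate
31 | (4aS,8aR)-2,2-(ethylenedioxy)-4a-methyldecahydronaphthalen-8-one (cis-fused) | C[C@@]12CCCC(=O)[C@@H]1CC1(OCCO1)CC2 | intermediate
32 | (4aS,8aR,E)-8-(bromomethylene)-2,2-(ethylenedioxy)-4a-methyldecahydronaphthalene | C[C@@]12CCC/C(=C\Br)[C@@H]1CC1(OCCO1)CC2 | intermediate
33 | (4aS,8aR,E)-8-(bromomethylene)-4a-methyloctahydronaphthalen-2(1H)-one | C[C@@]12CCC/C(=C\Br)[C@@H]1CC(=O)CC2 | intermediate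
34 | (4aS,8aR,E)-8-(bromomethylene)-4a-methyl-2-(trimethylsilyloxy)-3,4,4a,5,6,7,8,8a-octahydronaphthalene | C[C@@]12CCC/C(=C\Br)[C@@H]1C=C(O[Si](C)(C)C)CC2 | intermediate
35 | (1R,4aS,8aR,E)-8-(bromomethylene)-1,4a-dimethyloctahydronaphthalen-2(1H)-one | C[C@@]12CCC/C(=C\Br)[C@@H]1[C@@H](C)C(=O)CC2 | intermediate
36 | (1R,2R,4aS,8aR,E)-8-(bromomethylene)-1,2,4a-trimethyldecahydronaphthalen-2-ol (cis-fused; three methyls and H8a on one face, OH on the other) | C[C@@]12CCC/C(=C\Br)[C@@H]1[C@@H](C)[C@](C)(O)CC2 | intermediate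
37 | alkylzinc iodide from 19 (iodozinciomethyl decalin) | I[Zn]C[C@H]1[C@@H](C)CC[C@H]2C(C)(C)[C@@H](O[Si](C)(C)C(C)(C)C)CC[C@]12C | intermediate
38 | tert-butyldimethylsilyl ether of the target (E alkene; secondary OH silylated, tertiary OH free) | C[C@@H]1[C@H]2/C(=C/C[C@H]3[C@@H](C)CC[C@H]4C(C)(C)[C@@H](O[Si](C)(C)C(C)(C)C)CC[C@]34C)CCC[C@@]2(C)CC[C@@]1(C)O | intermediate
39 | CNP0338143.1 | C[C@@H]1[C@H]2/C(=C/C[C@H]3[C@@H](C)CC[C@H]4C(C)(C)[C@@H](O)CC[C@]34C)CCC[C@@]2(C)CC[C@@]1(C)O | target

**Step count**
Total: 27 steps. Longest linear sequence: 16 steps (steps 1–14, then 26 and 27); the left-half branch is steps 15–25.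

**Three steps most likely to fail**

1. Step 11 (key step). The cycloaddition may show poor π-facial discrimination by the silyloxy stereocentre, may leak through the exo-formyl (cis-fused) transition state, or the Lewis acid may isomerise the diene before ring closure. The fallback removes the resident stereocentre and uses catalyst control. It sets out from 14: Bu4NF gives the triene-1,6-diol F1, and Dess–Martin periodinane oxidises both alcohols to the 6-oxo trienal F2. F2 is cyclised by the same intramolecular Diels–Alder disconnection under a chiral cationic oxazaborolidine Lewis acid to the trans-fused 6-oxo octalin aldehyde F3. NaBH4 then reduces aldehyde and ketone (axial hydride delivery to the 5,5-dimethyl ketone gives the equatorial 6S alcohol) to the octalin diol F4, and H2 over Pd/C gives the saturated diol F5. I2/PPh3/imidazole converts only the primary alcohol, giving the iodo alcohol F6, and TBSOTf/2,6-lutidine returns the route to 19.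

2. Step 26. Transmetalation and reductive elimination between two hindered partners may be slow, so that protonation of the alkylzinc by the tertiary hydroxyl or β-hydride elimination takes over. The fallback is a B-alkyl Suzuki–Miyaura coupling. It sets out from 19: t-BuLi (Et2O, −78 °C) followed by 9-methoxy-9-borabicyclo[3.3.1]nonane gives the lithium alkyl(methoxy)borinate F7, which is coupled with 36 using Pd(dppf)Cl2 and aq. K3PO4 in DMF/THF and returns to the route at 38.

3. Step 22. The bulky ylide may olefinate the hindered ring-fusion ketone only slowly, so that enolisation (and with it loss of the cis fusion) competes. The fallback is a boron-Wittig olefination with a smaller nucleophile. It sets out from 31: LiCH(Bpin)2 (from CH2(Bpin)2 and lithium tetramethylpiperidide, THF, −78 °C to rt) gives the (E)-alkenyl pinacol boronate F8, boron ending up away from the branched ring-fusion carbon. Bromodeboronation with N-bromosuccinimide in MeCN (ipso substitution with retention, as for alkenylboron compounds) returns to the route at 32.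

**Further compounds**
F1 | step 11 | (2E,6S,8E,10E)-3,7,7-trimethyldodeca-2,8,10-triene-1,6-diol | C/C=C/C=C/C(C)(C)[C@@H](O)CC/C(C)=C/CO
F2 | step 11 | (2E,8E,10E)-3,7,7-trimethyl-6-oxododeca-2,8,10-trienal | C/C=C/C=C/C(C)(C)C(=O)CC/C(C)=C/C=O
F3 | step 11 | trans-fused 2,5,5,8a-tetramethyl-6-oxo-1,2,4a,5,6,7,8,8a-octahydronaphthalene-1-carbaldehyde (CHO, 2-CH3 and 8a-CH3 cis) | O=C[C@H]1[C@@H](C)C=C[C@H]2C(C)(C)C(=O)CC[C@]12C
F4 | step 11 | 5-(hydroxymethyl)-1,1,4a,6-tetramethyl-1,2,3,4,4a,5,6,8a-octahydronaphthalen-2-ol (equatorial secondary OH) | OC[C@H]1[C@@H](C)C=C[C@H]2C(C)(C)[C@@H](O)CC[C@]12C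
F5 | step 11 | 5-(hydroxymethyl)-1,1,4a,6-tetramethyldecahydronaphthalen-2-ol | OC[C@H]1[C@@H](C)CC[C@H]2C(C)(C)[C@@H](O)CC[C@]12C
F6 | step 11 | 5-(iodomethyl)-1,1,4a,6-tetramethyldecahydronaphthalen-2-ol | IC[C@H]1[C@@H](C)CC[C@H]2C(C)(C)[C@@H](O)CC[C@]12C
F7 | step 26 | lithium alkyl(methoxy)borinate from 19 and 9-methoxy-9-borabicyclo[3.3.1]nonane | [Li+].CO[B-]1(C[C@H]2[C@@H](C)CC[C@H]3C(C)(C)[C@@H](O[Si](C)(C)C(C)(C)C)CC[C@]23C)C4CCCC1CCC4
F8 | step 22 | (4aS,8aR,E)-2,2-(ethylenedioxy)-4a-methyl-8-[(4,4,5,5-tetramethyl-1,3,2-dioxaborolan-2-yl)methylene]decahydronaphthalene | C[C@@]12CCC/C(=C\B3OC(C)(C)C(C)(C)O3)[C@@H]1CC1(OCCO1)CC2
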